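## Retrosynthetic overview

1. Chromane numbering is used throughout (O1, C2, C3, C4, C4a, C5–C8, C8a). The last operations are removal of a temporary C4 carbonyl (Wolff–Kishner, with ester saponification) and conjugate addition of vinyl at C2, which leads back to the bicyclic 2-methyl-2,3-dihydro-4-pyranone 16.
2. Key disconnection: the carbocycle C4a–C5–C6–C7–C8–C8a is made by a formal [4+2] union (bonds C8–C8a and C4a–C5) of the 4-silyloxypyrylium ion from 2,6-dimethyl-4-pyranone 10 with the acyclic diene 9, which already carries both ester arms.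
3. Enabling feature: C8a carries the ring oxygen and a methyl group and C4a lies between C8a and C4, so the ring-fusion bond C8a–C4a is the enol-ether C=C of a symmetric 4-pyranone. C5 (quaternary)–C6–C7–C8 maps onto a 1,3-diene, and the second, untouched C2=C3 enone of the pyranone is kept for the vinyl group.
4. Ring order: the pyran ring is bought as 10; the carbocycle is closed last (step 5). Diene 9 comes from methyl isobutyrate by acylation, alkylation, enol triflation and Stille vinylation.
5. Stereocentres: C8a by the catalyst in step 5, C5 and C4a by the topology of the ring closure, C6 by directed hydrogenation, C4a corrected by epimerisation, C2 by cuprate attack anti to the 8a-methyl group.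

Key step: step 5

Remark: the sense of induction of the chiral hydrogen-bond donor in step 5 cannot be derived from a close analogue; the route is written for the catalyst enantiomer that gives the (8aR) series.

## Route

Step 1
Reactants: 1 methyl 2-methylpropanoate; 2 propanoyl chloride
Product: 3 methyl 2,2-dimethyl-3-oxopentanoate
Conditions: LDA, THF, −78 °C; then 2, −78 → 0 °C
Reagents that add atoms: propanoyl chloride (2), CCC(=O)Cl
Why: Claisen-type C-acylation of the lithium ester enolate with an acid chloride; the quaternary α-carbon of the product cannot enolise towards the ester, so over-acylation is not expected.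

Step 2
Reactants: 3 methyl 2,2-dimethyl-3-oxopentanoate; 4 methyl bromoacetate
Product: 5 dimethyl 2,2,4-trimethyl-3-oxohexanedioate (racemic)
Conditions: LDA, THF, −78 °C; then 4, −78 °C → rt
Reagents that add atoms: methyl bromoacetate (4), BrCC(=O)OC
Why: enolate alkylation at the only enolisable ketone position (the ethyl-ketone CH2) with a reactive α-halo ester; the new stereocentre becomes sp2 in step 3 and need not be controlled.

Step 3
Reactants: 5 dimethyl 2,2,4-trimethyl-3-oxohexanedioate; 6 N-phenylbis(trifluoromethanesulfonimide)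
Product: 7 dimethyl (3Z)-2,2,4-trimethyl-3-{[(trifluoromethyl)sulfonyl]oxy}hex-3-enedioate
Conditions: KHMDS, THF, −78 → 0 °C; then 6, 0 °C → rt
Reagents that add atoms: N-phenylbis(trifluoromethanesulfonimide) (6), O=S(=O)(N(c1ccccc1)S(=O)(=O)C(F)(F)F)C(F)(F)F
Why: O-sulfonylation of the ketone enolate (enol triflate formation, one regioisomer possible); the Z geometry (TfO cis to CH2CO2Me) is expected because the bulky C(CH3)2CO2Me group sits cis to the smaller methyl group (allylic 1,3-strain), and this geometry later becomes the configuration at C5.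

Step 4
Reactants: 7 enol triflate; 8 tributyl(ethenyl)stannane
Product: 9 dimethyl (3E)-3-ethenyl-2,2,4-trimethylhex-3-enedioate
Conditions: Pd(PPh3)4 (5 mol %), LiCl (3 equiv), THF, 65 °C
Reagents that add atoms: tributyl(ethenyl)stannane (8), C=C[Sn](CCCC)(CCCC)CCCC
Why: Stille coupling of an enol triflate, which proceeds with retention of alkene geometry, so the vinyl group ends cis to CH2CO2Me.

Step 5
Reactants: 9 dimethyl (3E)-3-ethenyl-2,2,4-trimethylhex-3-enedioate; 10 2,6-dimethyl-4H-pyran-4-one
Product: 14 methyl 2-[(4aS,5R,8aR)-5-(2-methoxy-2-oxoethyl)-2,5,8a-trimethyl-4-oxo-4a,5,8,8a-tetrahydro-4H-chromen-6-yl]-2-methylpropanoate, via silyloxypyrylium triflate 11 (not isolated), via open-chain allyl cation triflate 12 (not isolated), via O-silyl oxocarbenium triflate 13 (not isolated)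
Conditions: 10, TBSOTf (1.1 equiv), CH2Cl2, 0 °C; then 9, chiral tert-leucine-derived 2-arylpyrrolidine squaramide (10 mol %), 2,6-di-tert-butyl-4-methylpyridine (0.1 equiv), CH2Cl2/toluene, −78 → −30 °C; aq NaHCO3
Reagents that add atoms: 2,6-dimethyl-4H-pyran-4-one (10), CC1=CC(=O)C=C(C)O1
Why: Proposed new method: O-silylation turns 10 into the aromatic pyrylium 11; the unsubstituted CH2 terminus of 9 adds to its methyl-bearing α-carbon (future C8a) to give 12, a 2H-pyranyl silyl dienol ether tethered to a tertiary allyl cation, whose dienol-ether terminus (future C4a) then captures the cation at the fully substituted carbon (future C5) to give 13, which is desilylated on work-up. The closest known reaction types are Mukaiyama–Michael-type additions of silyl enol ethers and allylmetals to 4-silyloxypyrylium and benzopyrylium ions, including enantioselective anion-binding variants, and cation-accelerated (ionic) Diels–Alder reactions. The carbocycle closes by a stepwise [4+2]: the second bond forms by 6-endo attack of the dienol ether on the allyl cation through a boat-like array. C8a is set by the catalyst, whose squaramide binds triflate and shields one face of the planar pyrylium. C5 and C4a are set by the suprafacial closure with the pyranyl ring turned away from the C6 quaternary group (exo), so that the CH2CO2Me group that is cis to vinyl in (3E)-9 ends trans, and the C5 methyl cis, to the 8a-methyl, with H-4a also cis to it. The step needs regiocontrol and exo topology; the first is secured by the unsubstituted diene terminus (most nucleophilic, gives the tertiary allyl cation) and the second by the bulk of the C(CH3)2CO2Me group.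

Step 6
Reactants: 14 bicyclic dienone diester
Product: 15 methyl 2-[(4aS,5S,6R,8aR)-5-(2-methoxy-2-oxoethyl)-2,5,8a-trimethyl-4-oxo-4a,5,6,7,8,8a-hexahydro-4H-chromen-6-yl]-2-methylpropanoate
Conditions: [Ir(cod)(PCy3)(py)]PF6 (5 mol %), H2 (1 atm), CH2Cl2, 0 °C → rt
Reagents that add atoms: none
Why: ester-directed homogeneous hydrogenation: the C5 CH2CO2Me arm binds iridium and delivers H2 to its own face of C6=C7, giving C6 with H trans to the C5 methyl, while the push–pull C2=C3 bond of the vinylogous ester is expected to remain.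

Step 7
Reactants: 15 cis-fused hexahydrochromenone
Product: 16 methyl 2-[(4aR,5S,6R,8aR)-5-(2-methoxy-2-oxoethyl)-2,5,8a-trimethyl-4-oxo-4a,5,6,7,8,8a-hexahydro-4H-chromen-6-yl]-2-methylpropanoate
Conditions: DBU (0.2 equiv), toluene, 40 °C
Reagents that add atoms: none
Why: base-mediated epimerisation α to the ketone under thermodynamic control; the C4a–C4 bond moves from axial to equatorial on the cyclohexane chair, giving the trans-fused (4aR) isomer.

Step 8
Reactants: 16 trans-fused hexahydrochromenone; 17 ethenylmagnesium bromide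
Product: 18 methyl 2-[(2R,4aR,5S,6R,8aR)-2-ethenyl-5-(2-methoxy-2-oxoethyl)-2,5,8a-trimethyl-4-oxooctahydro-2H-chromen-6-yl]-2-methylpropanoate
Conditions: 17, CuBr·SMe2, THF/Me2S, −78 → −40 °C; aq NH4Cl
Reagents that add atoms: ethenylmagnesium bromide (17), C=C[Mg]Br
Why: copper-mediated conjugate addition to the 2-methyl-2,3-dihydro-4-pyranone, a reaction type with close precedent on 8a-methyl hexahydrochromen-4-ones; attack anti to the axial 8a-methyl (1,3 across the ring oxygen) sets C2 as 2R.

Step 9
Reactants: 18 vinyl keto diester; 19 potassium hydroxide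
Product: 22 2-[(2R,4aR,5S,6R,8aR)-5-(carboxymethyl)-2-ethenyl-2,5,8a-trimethyloctahydro-2H-chromen-6-yl]-2-methylpropanoic acid, via dipotassium keto dicarboxylate 20 (not isolated), via hydrazone dipotassium salt 21 (not isolated)
Conditions: KOH, diethylene glycol/H2O, 120 °C; then N2H4·H2O, 130 → 200 °C (water distilled off, under N2); aq HCl
Reagents that add atoms: potassium hydroxide (19), [K+].[OH-]
Why: saponification of both esters followed by Wolff–Kishner reduction (Huang–Minlon conditions) of the hindered C4 ketone through its hydrazone; no stereocentre is formed and C4a stays in its thermodynamic configuration.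

## Compound list

1 | methyl 2-methylpropanoate | CC(C)C(=O)OC | starting material
2 | propanoyl chloride | CCC(=O)Cl | starting material
3 | methyl 2,2-dimethyl-3-oxopentanoate | CCC(=O)C(C)(C)C(=O)OC | intermediate
4 | methyl bromoacetate | BrCC(=O)OC | starting material
5 | dimethyl 2,2,4-trimethyl-3-oxohexanedioate (racemic) | COC(=O)CC(C)C(=O)C(C)(C)C(=O)OC | intermediate
6 | N-phenylbis(trifluoromethanesulfonimide) | O=S(=O)(N(c1ccccc1)S(=O)(=O)C(F)(F)F)C(F)(F)F | starting material
7 | dimethyl (3Z)-2,2,4-trimethyl-3-{[(trifluoromethyl)sulfonyl]oxy}hex-3-enedioate | COC(=O)C/C(C)=C(\OS(=O)(=O)C(F)(F)F)C(C)(C)C(=O)OC | intermediate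
8 | tributyl(ethenyl)stannane | C=C[Sn](CCCC)(CCCC)CCCC | starting material
9 | dimethyl (3E)-3-ethenyl-2,2,4-trimethylhex-3-enedioate | COC(=O)C/C(C)=C(\C=C)C(C)(C)C(=O)OC | intermediate
10 | 2,6-dimethyl-4H-pyran-4-one | CC1=CC(=O)C=C(C)O1 | starting material
11 | 4-[(tert-butyldimethylsilyl)oxy]-2,6-dimethylpyrylium trifluoromethanesulfonate | Cc1cc(O[Si](C)(C)C(C)(C)C)cc(C)[o+]1.[O-]S(=O)(=O)C(F)(F)F | intermediate (not isolated)
12 | triflate of the open-chain cation: (2R)-4-silyloxy-2,6-dimethyl-2H-pyran whose C2 carries the CH2 terminus of 9, the charge delocalised over the resulting allyl unit (one resonance form drawn) | CC1=CC(O[Si](C)(C)C(C)(C)C)=C[C@@](C)(CC=C(C(C)(C)C(=O)OC)[C+](C)CC(=O)OC)O1.[O-]S(=O)(=O)C(F)(F)F | intermediate (not isolated)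
13 | O-tert-butyldimethylsilyl oxocarbenium triflate of 14 (same configuration) | CC1=CC(=[O+][Si](C)(C)C(C)(C)C)[C@H]2[C@@](C)(CC(=O)OC)C(C(C)(C)C(=O)OC)=CC[C@@]2(C)O1.[O-]S(=O)(=O)C(F)(F)F | intermediate (not isolated)
14 | methyl 2-[(4aS,5R,8aR)-5-(2-methoxy-2-oxoethyl)-2,5,8a-trimethyl-4-oxo-4a,5,8,8a-tetrahydro-4H-chromen-6-yl]-2-methylpropanoate | CC1=CC(=O)[C@H]2[C@@](C)(CC(=O)OC)C(C(C)(C)C(=O)OC)=CC[C@@]2(C)O1 | intermediate
15 | methyl 2-[(4aS,5S,6R,8aR)-5-(2-methoxy-2-oxoethyl)-2,5,8a-trimethyl-4-oxo-4a,5,6,7,8,8a-hexahydro-4H-chromen-6-yl]-2-methylpropanoate | CC1=CC(=O)[C@H]2[C@@](C)(CC(=O)OC)[C@H](C(C)(C)C(=O)OC)CC[C@@]2(C)O1 | intermediate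
16 | methyl 2-[(4aR,5S,6R,8aR)-5-(2-methoxy-2-oxoethyl)-2,5,8a-trimethyl-4-oxo-4a,5,6,7,8,8a-hexahydro-4H-chromen-6-yl]-2-methylpropanoate | CC1=CC(=O)[C@@H]2[C@@](C)(CC(=O)OC)[C@H](C(C)(C)C(=O)OC)CC[C@@]2(C)O1 | intermediate
17 | ethenylmagnesium bromide | C=C[Mg]Br | starting material
18 | methyl 2-[(2R,4aR,5S,6R,8aR)-2-ethenyl-5-(2-methoxy-2-oxoethyl)-2,5,8a-trimethyl-4-oxooctahydro-2H-chromen-6-yl]-2-methylpropanoate | C=C[C@@]1(C)CC(=O)[C@@H]2[C@@](C)(CC(=O)OC)[C@H](C(C)(C)C(=O)OC)CC[C@@]2(C)O1 | intermediate
19 | potassium hydroxide | [K+].[OH-] | starting material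
20 | dipotassium salt of the 4-oxo diacid corresponding to 18 (same configuration) | C=C[C@@]1(C)CC(=O)[C@@H]2[C@@](C)(CC(=O)[O-])[C@H](C(C)(C)C(=O)[O-])CC[C@@]2(C)O1.[K+].[K+] | intermediate (not isolated)
21 | dipotassium salt of the C4 hydrazone of 20 (same configuration) | C=C[C@@]1(C)CC(=NN)[C@@H]2[C@@](C)(CC(=O)[O-])[C@H](C(C)(C)C(=O)[O-])CC[C@@]2(C)O1.[K+].[K+] | intermediate (not isolated)
22 | 2-[(2R,4aR,5S,6R,8aR)-5-(carboxymethyl)-2-ethenyl-2,5,8a-trimethyloctahydro-2H-chromen-6-yl]-2-methylpropanoic acid | C=C[C@@]1(C)CC[C@@H]2[C@@](C)(CC(=O)O)[C@H](C(C)(C)C(=O)O)CC[C@@]2(C)O1 | target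

## Step count and risks

Total step count: 9. Longest linear sequence: 9 steps (from methyl 2-methylpropanoate; 10 enters at step 5).

Steps most likely to fail:

1. Step 5 (Proposed new method). The hindered, ester-bearing diene may be too weak a nucleophile for the methyl-stabilised pyrylium ion. The open allyl cation may be intercepted by an ester carbonyl instead of closing. The closure may take the pyranyl-endo topology, giving the wrong C5/C8a relationship, and the ion-pair catalyst may give poor facial control. Fallback with known chemistry, setting out from 9: the diene is combined with the doubly activated, chelating dienophile methyl 2,6-dimethyl-4-oxo-4H-pyran-3-carboxylate F1, made from commercial 2,6-dimethyl-4-oxo-4H-pyran-3-carboxylic acid with TMSCHN2. A Diels–Alder reaction under two-point-binding chiral Lewis acid catalysis (Cu(OTf)2 with (S,S)-tert-butyl-bis(oxazoline), CH2Cl2, or at high pressure) should give the 4a-carboxylate adduct methyl (4aR,5S,8aR)-5-(2-methoxy-2-oxoethyl)-6-(1-methoxy-2-methyl-1-oxopropan-2-yl)-2,5,8a-trimethyl-4-oxo-8,8a-dihydro-4H-chromene-4a(5H)-carboxylate F2. Krapcho dealkoxycarbonylation of its β-keto ester (LiCl, wet DMSO, 150 °C) comes back to the route at 14.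

2. Step 9. Under hot alkali the β-alkoxy ketone may open by E1cB cleavage of a ring C–O bond before the hindered C4 hydrazone forms, and diimide formed from hydrazine and air could reduce the vinyl group. Fallback setting out from 18: NaBH4 (MeOH, 0 °C) should give the C4 alcohol methyl 2-[(2R,4aS,5S,6R,8aR)-2-ethenyl-4-hydroxy-5-(2-methoxy-2-oxoethyl)-2,5,8a-trimethyloctahydro-2H-chromen-6-yl]-2-methylpropanoate F4. NaH, CS2 and MeI (THF) convert it to the S-methyl xanthate F5, and Barton–McCombie reduction (Bu3SnH, AIBN, toluene, 110 °C) gives the deoxygenated diester methyl 2-[(2R,4aR,5S,6R,8aR)-2-ethenyl-5-(2-methoxy-2-oxoethyl)-2,5,8a-trimethyloctahydro-2H-chromen-6-yl]-2-methylpropanoate F6. Saponification (KOH, ethylene glycol/H2O, 150 °C; aq HCl), now without a ketone in the molecule, comes back to the route at 22.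

3. Step 6. Non-directed delivery of hydrogen from the more open face would give the C6 epimer, and the dihydropyranone C=C might also be reduced. Fallback setting out from 14: the order is reversed and the mechanism changed. DBU (toluene, 40 °C) first equilibrates C4a to the trans-fused dienone methyl 2-[(4aR,5R,8aR)-5-(2-methoxy-2-oxoethyl)-2,5,8a-trimethyl-4-oxo-4a,5,8,8a-tetrahydro-4H-chromen-6-yl]-2-methylpropanoate F3, in which both axial methyl groups shield one face. Metal-hydride hydrogen-atom-transfer hydrogenation (Mn(dpm)3, PhSiH3, t-BuOOH, i-PrOH, rt) of the trisubstituted C6=C7 bond should then give the thermodynamically preferred C6 configuration and comes back to the route at 16, so steps 6 and 7 are both replaced.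

Further compounds
F1 | step 5 | methyl 2,6-dimethyl-4-oxo-4H-pyran-3-carboxylate | CC1=CC(=O)C(C(=O)OC)=C(C)O1
F2 | step 5 | methyl (4aR,5S,8aR)-5-(2-methoxy-2-oxoethyl)-6-(1-methoxy-2-methyl-1-oxopropan-2-yl)-2,5,8a-trimethyl-4-oxo-8,8a-dihydro-4H-chromene-4a(5H)-carboxylate | CC1=CC(=O)[C@@]2(C(=O)OC)[C@@](C)(CC(=O)OC)C(C(C)(C)C(=O)OC)=CC[C@@]2(C)O1
F3 | step 6 | methyl 2-[(4aR,5R,8aR)-5-(2-methoxy-2-oxoethyl)-2,5,8a-trimethyl-4-oxo-4a,5,8,8a-tetrahydro-4H-chromen-6-yl]-2-methylpropanoate | CC1=CC(=O)[C@@H]2[C@@](C)(CC(=O)OC)C(C(C)(C)C(=O)OC)=CC[C@@]2(C)O1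
F4 | step 9 | methyl 2-[(2R,4aS,5S,6R,8aR)-2-ethenyl-4-hydroxy-5-(2-methoxy-2-oxoethyl)-2,5,8a-trimethyloctahydro-2H-chromen-6-yl]-2-methylpropanoate (C4 epimers) | C=C[C@@]1(C)CC(O)[C@@H]2[C@@](C)(CC(=O)OC)[C@H](C(C)(C)C(=O)OC)CC[C@@]2(C)O1
F5 | step 9 | O-[(2R,4aS,5S,6R,8aR)-2-ethenyl-5-(2-methoxy-2-oxoethyl)-6-(1-methoxy-2-methyl-1-oxopropan-2-yl)-2,5,8a-trimethyloctahydro-2H-chromen-4-yl] S-methyl carbonodithioate (C4 epimers) | C=C[C@@]1(C)CC(OC(=S)SC)[C@@H]2[C@@](C)(CC(=O)OC)[C@H](C(C)(C)C(=O)OC)CC[C@@]2(C)O1
F6 | step 9 | methyl 2-[(2R,4aR,5S,6R,8aR)-2-ethenyl-5-(2-methoxy-2-oxoethyl)-2,5,8a-trimethyloctahydro-2H-chromen-6-yl]-2-methylpropanoate | C=C[C@@]1(C)CC[C@@H]2[C@@](C)(CC(=O)OC)[C@H](C(C)(C)C(=O)OC)CC[C@@]2(C)O1
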